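Acerosin is disconnected across pyrone ring C: C4 becomes carbon monoxide, C4a an iodide-bearing carbon of ring A, and C3–C2 with ring B an arylacetylene. In ring A, C4a sits between the C5 oxygen and the C8a oxygen, and the 6-OMe/7-OBn/8-OMe array makes these two oxygens equivalent, so a palladium-catalysed carbonylative alkyne coupling with in situ closure forms C4a–C4, C4–C3 and O1–C2 in one operation with no regiochemical question. The precursor is a mirror-symmetric 5-benzyloxy-4,6-dimethoxy-2-iodoresorcinol, carried into the coupling as its diacetate to ease oxidative addition and handling. One hydrogenolysis then frees both benzyl-masked phenols.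

Key step: step 7

Remark: the target has no stereocenter. Diethylamine is assumed to remove both acetyl groups of 7 during the key step, so the flavone should be isolated as its free 5-hydroxy form 13.

Step 1
Reactants: 1 2,6-dimethoxyphenol (syringol)
Product: 2 2-(benzyloxy)-1,3-dimethoxybenzene
Conditions: BnBr, K2CO3, DMF, 60 °C
Reagents that add atoms: benzyl bromide, BrCc1ccccc1
Why: Williamson ether synthesis of an acidic phenol with a reactive benzylic bromide should be straightforward, and capping the central oxygen leaves the two methoxy groups to direct the next step.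

Step 2
Reactants: 2 2-(benzyloxy)-1,3-dimethoxybenzene
Product: 3 3-(benzyloxy)-1,5-dibromo-2,4-dimethoxybenzene
Conditions: NBS (2.1 equiv), MeCN, 0 °C to rt, dark
Reagents that add atoms: N-bromosuccinimide, O=C1CCC(=O)N1Br
Why: Electrophilic aromatic bromination should take both equivalent sites that are ortho to one methoxy and para to the other, because the third C–H is meta to both methoxy groups and para only to the twisted central benzyloxy group.

Step 3
Reactants: 3 3-(benzyloxy)-1,5-dibromo-2,4-dimethoxybenzene
Product: 5 5-(benzyloxy)-4,6-dimethoxybenzene-1,3-diol, via bis(pinacolboronate) 4 (not isolated)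
Conditions: B2pin2, Pd(dppf)Cl2, KOAc, 1,4-dioxane, 90 °C; then 30% H2O2, AcOH, THF, 0 °C to rt (under N2)
Reagents that add atoms: hydrogen peroxide, OO; bis(pinacolato)diboron, CC1(C)OB(OC1(C)C)B1OC(C)(C)C(C)(C)O1 (boron of intermediate 4 only)
Why: Twofold Miyaura borylation followed by peroxide oxidation of the aryl boronates (1,2-aryl shift from boron to oxygen) is a standard bromide-to-phenol exchange that benzyl and methyl ethers tolerate.

Step 4
Reactants: 5 5-(benzyloxy)-4,6-dimethoxybenzene-1,3-diol
Product: 7 5-(benzyloxy)-2-iodo-4,6-dimethoxy-1,3-phenylene diacetate, via iodoresorcinol 6 (not isolated)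
Conditions: NIS (1.0 equiv), MeCN, 0 °C, dark; then Ac2O, Et3N, DMAP, 0 °C to rt
Reagents that add atoms: N-iodosuccinimide, O=C1CCC(=O)N1I; acetic anhydride, CC(=O)OC(C)=O
Why: Electrophilic aromatic iodination can only take the single ring C–H, which two ortho hydroxyls activate, and DMAP-catalysed O-acetylation in the same flask should trap the air- and light-sensitive iodoresorcinol as a stable, less electron-rich diacetate.

Step 5
Reactants: 8 3-hydroxy-4-methoxybenzaldehyde (isovanillin)
Product: 9 3-(benzyloxy)-4-methoxybenzaldehyde
Conditions: BnBr, K2CO3, DMF, rt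
Reagents that add atoms: benzyl bromide, BrCc1ccccc1
Why: Williamson ether synthesis of the phenol should proceed cleanly since the aldehyde is inert to carbonate base.

Step 6
Reactants: 9 3-(benzyloxy)-4-methoxybenzaldehyde
Product: 10 2-(benzyloxy)-4-ethynyl-1-methoxybenzene
Conditions: dimethyl (1-diazo-2-oxopropyl)phosphonate, K2CO3, MeOH, rt
Reagents that add atoms: dimethyl (1-diazo-2-oxopropyl)phosphonate, COP(=O)(OC)C(=[N+]=[N-])C(C)=O
Why: The Seyferth–Gilbert homologation in its Ohira–Bestmann form should convert the non-enolisable aryl aldehyde into the terminal alkyne under mild base that leaves the benzyl ether untouched.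

Step 7
Reactants: 7 5-(benzyloxy)-2-iodo-4,6-dimethoxy-1,3-phenylene diacetate; 10 2-(benzyloxy)-4-ethynyl-1-methoxybenzene
Product: 13 7-(benzyloxy)-2-[3-(benzyloxy)-4-methoxyphenyl]-5-hydroxy-6,8-dimethoxy-4H-chromen-4-one, via aryl ynone diacetate 11 (not isolated), via diethylamino enaminone 12 (not isolated)
Conditions: PdCl2(PPh3)2 (5 mol%), dppp, thiourea, DBU, Et2NH (excess), CO (1 atm), 40 °C
Reagents that add atoms: carbon monoxide, [C-]#[O+]; diethylamine, CCNCC (nitrogen of intermediate 12 only)
Why: Zerovalent palladium inserts into the C–I bond of 7, carbon monoxide insertion gives the aroyl-palladium species, and coupling with the base-activated alkyne 10 delivers ynone 11; diethylamine then adds to the ynone and aminolyses both acetates to give enaminone 12, whose phenol displaces the amine at C2. The closest known reaction type is the palladium-catalysed carbonylative Sonogashira annulation of ortho-iodophenol acetates with terminal arylacetylenes to flavones under carbon monoxide at atmospheric pressure. Ring C closes by 6-endo oxa-Michael addition–elimination on the enaminone (the O1–C2 bond), and no stereocenter is formed. The selectivity needed is 6-endo closure to the flavone over 5-exo closure to the aurone, and the secondary amine secures it by turning the ynone into an enaminone before the phenol can attack the triple bond. Regiochemistry needs no control, because the two oxygens flanking the iodide carbon of 7 are related by the mirror plane through C2 and C5 of the arene, so either closes to the same product and the other ends as the hydrogen-bonded 5-OH. The acetates keep the ring from becoming a phenoxide before oxidative addition, which is the slow event on this electron-rich, doubly ortho-substituted iodide.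

Step 8
Reactants: 13 7-(benzyloxy)-2-[3-(benzyloxy)-4-methoxyphenyl]-5-hydroxy-6,8-dimethoxy-4H-chromen-4-one
Product: 14 acerosin, 5,7-dihydroxy-2-(3-hydroxy-4-methoxyphenyl)-6,8-dimethoxy-4H-chromen-4-one
Conditions: H2 (1 atm), 10% Pd/C, EtOAc/MeOH, rt
Reagents that add atoms: none
Why: Catalytic hydrogenolysis should cleave both benzyl aryl ethers, while the aryl methyl ethers and the conjugated pyrone are expected to survive at atmospheric pressure if the reaction is stopped once debenzylation is complete.

Compound list
1 | 2,6-dimethoxyphenol (syringol) | COc1cccc(OC)c1O | starting material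
2 | 2-(benzyloxy)-1,3-dimethoxybenzene | COc1cccc(OC)c1OCc1ccccc1 | intermediate
3 | 3-(benzyloxy)-1,5-dibromo-2,4-dimethoxybenzene | COc1c(Br)cc(Br)c(OC)c1OCc1ccccc1 | intermediate
4 | 2,2'-[5-(benzyloxy)-4,6-dimethoxy-1,3-phenylene]bis(4,4,5,5-tetramethyl-1,3,2-dioxaborolane) | COc1c(B2OC(C)(C)C(C)(C)O2)cc(B2OC(C)(C)C(C)(C)O2)c(OC)c1OCc1ccccc1 | intermediate (not isolated)
5 | 5-(benzyloxy)-4,6-dimethoxybenzene-1,3-diol | COc1c(O)cc(O)c(OC)c1OCc1ccccc1 | intermediate
6 | 5-(benzyloxy)-2-iodo-4,6-dimethoxybenzene-1,3-diol | COc1c(O)c(I)c(O)c(OC)c1OCc1ccccc1 | intermediate (not isolated)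
7 | 5-(benzyloxy)-2-iodo-4,6-dimethoxy-1,3-phenylene diacetate | COc1c(OC(C)=O)c(I)c(OC(C)=O)c(OC)c1OCc1ccccc1 | intermediate
8 | 3-hydroxy-4-methoxybenzaldehyde (isovanillin) | COc1ccc(C=O)cc1O | starting material
9 | 3-(benzyloxy)-4-methoxybenzaldehyde | COc1ccc(C=O)cc1OCc1ccccc1 | intermediate
10 | 2-(benzyloxy)-4-ethynyl-1-methoxybenzene | C#Cc1ccc(OC)c(OCc2ccccc2)c1 | intermediate
11 | 5-(benzyloxy)-2-{3-[3-(benzyloxy)-4-methoxyphenyl]prop-2-ynoyl}-4,6-dimethoxy-1,3-phenylene diacetate | COc1ccc(C#CC(=O)c2c(OC(C)=O)c(OC)c(OCc3ccccc3)c(OC)c2OC(C)=O)cc1OCc1ccccc1 | intermediate (not isolated)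
12 | (E)-1-[4-(benzyloxy)-2,6-dihydroxy-3,5-dimethoxyphenyl]-3-[3-(benzyloxy)-4-methoxyphenyl]-3-(diethylamino)prop-2-en-1-one | CCN(CC)/C(=C/C(=O)c1c(O)c(OC)c(OCc2ccccc2)c(OC)c1O)c1ccc(OC)c(OCc2ccccc2)c1 | intermediate (not isolated)
13 | 7-(benzyloxy)-2-[3-(benzyloxy)-4-methoxyphenyl]-5-hydroxy-6,8-dimethoxy-4H-chromen-4-one | COc1ccc(-c2cc(=O)c3c(O)c(OC)c(OCc4ccccc4)c(OC)c3o2)cc1OCc1ccccc1 | intermediate
14 | acerosin, 5,7-dihydroxy-2-(3-hydroxy-4-methoxyphenyl)-6,8-dimethoxy-4H-chromen-4-one | COc1ccc(-c2cc(=O)c3c(O)c(OC)c(O)c(OC)c3o2)cc1O | target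

Total step count: 8 steps.
Longest linear sequence: 6 steps (steps 1, 2, 3, 4, 7 and 8); the alkyne arm (steps 5 and 6) joins at step 7.

Steps most likely to fail

Step 7. Oxidative addition to the hindered, electron-rich iodide may be slow enough that hydrodeiodination takes over. The aroyl-palladium species may also be captured by diethylamine as an amide before the alkyne couples, and the acetyl group on the 5-oxygen may be lost only in part. The fallback builds ring C by the classical chalcone route; it sets out from 5 and 9 and returns at 13. Friedel–Crafts C-acetylation of 5 at its only ring C–H (Ac2O, BF3·OEt2, 0 °C to rt, aqueous work-up) should give 1-[4-(benzyloxy)-2,6-dihydroxy-3,5-dimethoxyphenyl]ethan-1-one F1. Claisen–Schmidt condensation of this ketone with aldehyde 9 (KOH, EtOH, rt, prolonged) should give (E)-1-[4-(benzyloxy)-2,6-dihydroxy-3,5-dimethoxyphenyl]-3-[3-(benzyloxy)-4-methoxyphenyl]prop-2-en-1-one F2. Oxidative cyclisation of the chalcone with catalytic I2 in DMSO at 120 °C should then give 13, again without a regiochemical choice because the two hydroxyls are equivalent.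

Step 3. The second borylation may stall, hydrodebromination may compete, and the very electron-rich resorcinol may be oxidised further by the peroxide. The fallback replaces boron chemistry by direct palladium-catalysed C–O coupling with hydroxide; it sets out from 3 and returns at 5. Both C–Br bonds would be hydroxylated with Pd2(dba)3, tBuXPhos and KOH in 1,4-dioxane/H2O at 100 °C under N2, followed by acidification; no new compound is made (F0).

Step 4. The iodinating agent may oxidise the pentaoxygenated ring instead of substituting it, or iodine may be lost again during acylation. The fallback installs iodine by directed ortho-metalation instead of electrophilic substitution; it sets out from 5 and returns at 6, which is acetylated to 7 as in the second half of step 4. Treatment of 5 with MOMCl and i-Pr2NEt in CH2Cl2 should give 3-(benzyloxy)-2,4-dimethoxy-1,5-bis(methoxymethoxy)benzene F3. Lithiation of this ether at the C–H flanked by the two MOM ethers (n-BuLi, THF, 0 °C) and quenching with I2 should give 1-(benzyloxy)-4-iodo-2,6-dimethoxy-3,5-bis(methoxymethoxy)benzene F4. Mild acid (HCl, MeOH, rt) should then release 6.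

Further compounds
F1 | step 7 | 1-[4-(benzyloxy)-2,6-dihydroxy-3,5-dimethoxyphenyl]ethan-1-one | CC(=O)c1c(O)c(OC)c(OCc2ccccc2)c(OC)c1O
F2 | step 7 | (E)-1-[4-(benzyloxy)-2,6-dihydroxy-3,5-dimethoxyphenyl]-3-[3-(benzyloxy)-4-methoxyphenyl]prop-2-en-1-one | COc1ccc(/C=C/C(=O)c2c(O)c(OC)c(OCc3ccccc3)c(OC)c2O)cc1OCc1ccccc1
F0 | step 3 | none | none
F3 | step 4 | 3-(benzyloxy)-2,4-dimethoxy-1,5-bis(methoxymethoxy)benzene | COCOc1cc(OCOC)c(OC)c(OCc2ccccc2)c1OC
F4 | step 4 | 1-(benzyloxy)-4-iodo-2,6-dimethoxy-3,5-bis(methoxymethoxy)benzene | COCOc1c(I)c(OCOC)c(OC)c(OCc2ccccc2)c1OC
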